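To whoever takes over the bench: the flasks teal, amber and blue hold the same charges and differ in how long X is fed.

| setting | ash | elm | teal | amber | blue |
|---|---|---|---|---|---|
| X | 0.018 M (fed, over 4.0 min) | 0.018 M (fed, over 4.0 min) | 0.018 M (fed, over 4.0 min) | 0.018 M (fed, over 8.0 min) | 0.018 M (fed, over 15 min) |
| E | 0.0144 M | 0.0144 M | 0.0144 M | 0.0144 M | 0.0144 M |
| J | 0.27 mM | 0.41 mM | 0.54 mM | 0.54 mM | 0.54 mM |
| remark | run made earlier | run made earlier |  |  |  |
| time |  |  | 25 min | 25 min | 25 min |

| run | time / min | Q / % | X / % |
|---|---|---|---|
| ash | 2.50 | 2.7 | 58.5 |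
| ash | 5.00 | 9.7 | 88.7 |
| ash | 8.00 | 18.3 | 80.9 |
| ash | 15.0 | 36.3 | 62.8 |
| ash | 30.0 | 65.2 | 32.6 |
| elm | 2.50 | 4.1 | 55.5 |
| elm | 8.00 | 27.2 | 71.3 |
| elm | 15.0 | 52.2 | 46.5 |
| elm | 20.0 | 65.2 | 32.8 |
| elm | 30.0 | 77.4 | 20.5 |

(scatter of a reading: 0.5 percentage points)

* amount of Q at the end, in percent of the X charged for teal, amber, blue, in this order
* how the row runs (falls, then rises / rises, then falls / rises all the way / hardly changes / falls all the way)

- the numbers in the tables scatter with a standard deviation of 0.5 percentage points
- "hardly changes" means that all values lie within two and a half points (for a concentration: within two and a half percent of the largest)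
- percentages count the whole charge, also what has not yet gone in

The easy step is a count. I assume each Q uses one E, and the E charge 0.0144 M is smaller than the X charge 0.018 M, which makes E the limiting reagent; this gives the ceiling C, the E charge divided by the X charge, 80.0%. The elm run does not contradict it: Q stands at 77.4% at 30.0 min and is slowing.

That solves the late end. For the early end I read the decay of X in the ash run between 8.00 min and 30.0 min, and scaling in proportion to J gives a rate constant k = 0.0826 min⁻¹ at 0.54 mM. The elm run, read the same way between 8.00 min and 15.0 min, gives 0.0804 min⁻¹.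

A steady feed delivers X late by half the dosing time on average. With no ceiling, a first-order decay at k reaches C after a mean reaction time of 19.5 min. The time 25 min less that delay gives 23.0 min in teal, 21.0 min in amber and 17.5 min in blue.

Joining the ends, the time needed lies between amber's and blue's. So I expect teal and amber close under C, blue lower, and a falling row. Please leave the feed short: blue's longer feed gives up 5.50 min of reaction time against teal's.

The forecast gives 76%, 74.7% and 71.7%, falls all the way, holding that “Slower feeding keeps X low early, which wastes time”.

The flasks give 78.6%, 77.8% and 75.1%: the row falls all the way, as I reckoned.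

    X + J → Z (k = 6.10 L mol⁻¹ s⁻¹)
    E + D ⇌ G, settled at all times (K = 1900 L mol⁻¹)
    E + Z ⇌ L (K = 34.0 L mol⁻¹, k = 27.0 L mol⁻¹ s⁻¹)
    D → J + Q (k = 1.80 s⁻¹)
    L → D (k = 0.600 s⁻¹)

At the end of teal, the forward step E + Z → L alone would halve E in 0.93 min, far shorter than the 24 min in which X + J → Z alone would halve X. There 85.1% of the catalyst stands as Z, the resting state at that moment, and 1.7% of the E charge remains, so C times the E used is 78.6%, against 78.6% of Q. In blue, with 6.0% of its E remaining, the same product is 75.2%, against 75.1%.

(The earlier runs and the new flask are simulated for an exercise; scatter was added.)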